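## Retrosynthetic overview

1. The γ-lactone (ring B: O–C12–C11–C7–C6) is closed last, at the O–C6 bond, by anodic dehydrogenative lactonization of a germacra-1(10),4,11(13)-trien-12-oic acid with no functional group at C6; this step also sets the C6 stereocenter.
2. The ten-membered carbocycle (ring A) comes from ring-closing metathesis at C1=C10 (Z) of an open-chain acid.
3. C8/C9 (syn diol) and C10 come from a reagent-controlled (Z)-γ-alkoxyallylboration of a C8 aldehyde; C7 from an auxiliary-controlled alkylation of an itaconate-derived imide with an (E)-allylic bromide (C1–C6; 4E from alkyne carboalumination; C2 from (S)-epichlorohydrin).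
4. Enabling feature: C6–H2 is allylic to C4=C5 and γ to the C12 carboxyl group, so O(C12)···H–C6 transfer runs through a six-membered ring (O–C12–C11–C7–C6–H); C12 is an sp2-bound (α-methylene) carboxyl whose O-radical decarboxylates slowly; the competing C8–H is deactivated by the angelate oxygen.
5. Ring order: ring A first, ring B last.

Key step: step 19

Remarks: the target SMILES is read as 2S,6R,7S,8R,9R, 1(10)Z, 4E, with a (Z)-2-methylbut-2-enoate (angelate) on O8 and an acetate on O9. Germacrane numbering is used for locants in the text (C12 = carboxyl carbon, C13 = exocyclic methylene, C14 on C10, C15 on C4). Alkoxides, enolates and carboxylates formed by simple deprotonation are treated as part of the conditions and are not numbered.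

## Route

Step 1
Reactants: 1 (S)-epichlorohydrin; 2 ethynyltrimethylsilane
Product: 3 (2S)-1-chloro-5-(trimethylsilyl)pent-4-yn-2-ol
Conditions: 2, nBuLi, THF, −78 °C; BF3·OEt2; then 1, −78 °C
Reagents that add atoms: none
Why: The lithium acetylide opens the BF3-activated epoxide at its CH2 carbon (Yamaguchi–Hirao alkynylation), so the stereocenter of 1 is carried over unchanged as C2.

Step 2
Reactants: 3 (2S)-1-chloro-5-(trimethylsilyl)pent-4-yn-2-ol
Product: 5 (3S)-6-(trimethylsilyl)hex-1-en-5-yn-3-ol, via epoxide 4 (not isolated)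
Conditions: Me3S+ I−, nBuLi, THF, −20 °C to rt
Reagents that add atoms: trimethylsulfonium iodide (C[S+](C)C.[I-])
Why: Base closes the chlorohydrin to epoxide 4, dimethylsulfonium methylide opens it at CH2 and the betaine loses Me2S to give the vinyl carbinol (one-carbon homologation of an epoxide to an allylic alcohol), without touching the C–O stereocenter.

Step 3
Reactants: 5 (3S)-6-(trimethylsilyl)hex-1-en-5-yn-3-ol
Product: 6 TBS ether of 5
Conditions: TBSCl, imidazole, DMF, rt
Reagents that add atoms: tert-butyldimethylsilyl chloride (CC(C)(C)[Si](C)(C)Cl)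
Why: Standard silylation of a secondary allylic alcohol.

Step 4
Reactants: 6 TBS ether of 5
Product: 7 tert-butyl{[(3S)-hex-1-en-5-yn-3-yl]oxy}dimethylsilane
Conditions: K2CO3, MeOH, rt
Reagents that add atoms: none
Why: Methoxide removes the alkynyl silyl group selectively (protodesilylation), the silyl ether being stable under these conditions.

Step 5
Reactants: 7 tert-butyl{[(3S)-hex-1-en-5-yn-3-yl]oxy}dimethylsilane
Product: 9 (2E,5S)-5-{[tert-butyl(dimethyl)silyl]oxy}-3-methylhepta-2,6-dien-1-ol, via alkenylalane 8 (not isolated)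
Conditions: Me3Al, Cp2ZrCl2 (cat.), H2O (1 equiv), CH2Cl2, −20 °C; then (CH2O)n, THF, rt
Reagents that add atoms: trimethylaluminium (C[Al](C)C); formaldehyde as paraformaldehyde (C=O)
Why: Zr-catalysed syn-carboalumination of the terminal alkyne (Negishi carboalumination) puts CH3 on C4 and Al on C5, which fixes the 4E trisubstituted olefin, and alkenylalane 8 then adds to formaldehyde to bring in C6.

Step 6
Reactants: 9 (2E,5S)-5-{[tert-butyl(dimethyl)silyl]oxy}-3-methylhepta-2,6-dien-1-ol
Product: 10 {[(3S,5E)-7-bromo-5-methylhepta-1,5-dien-3-yl]oxy}(tert-butyl)dimethylsilane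
Conditions: CBr4, PPh3, CH2Cl2, 0 °C
Reagents that add atoms: tetrabromomethane (BrC(Br)(Br)Br)
Why: Appel bromination of the primary allylic alcohol proceeds without allylic transposition and keeps the E olefin.

Step 7
Reactants: 11 itaconic anhydride; 12 (4R)-4-benzyl-1,3-oxazolidin-2-one
Product: 13 4-[(4R)-4-benzyl-2-oxo-1,3-oxazolidin-3-yl]-2-methylidene-4-oxobutanoic acid
Conditions: 12, nBuLi, THF, −78 °C; then 11, −78 °C; aq. HCl
Reagents that add atoms: none
Why: N-Acylation by a cyclic anhydride: the lithiated oxazolidinone should open the anhydride at the non-conjugated, more electrophilic carbonyl group (the site that alcohols attack), giving the C8 imide and leaving the α-methylene carboxyl group (C12) free.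

Step 8
Reactants: 13 4-[(4R)-4-benzyl-2-oxo-1,3-oxazolidin-3-yl]-2-methylidene-4-oxobutanoic acid
Product: 14 tert-butyl ester of 13
Conditions: tert-butyl 2,2,2-trichloroacetimidate, BF3·OEt2 (cat.), CH2Cl2/cyclohexane, rt
Reagents that add atoms: tert-butyl 2,2,2-trichloroacetimidate (CC(C)(C)OC(=N)C(Cl)(Cl)Cl)
Why: Acid-catalysed tert-butylation with the trichloroacetimidate esterifies the acid without base, so the exocyclic olefin is not moved into conjugation.

Step 9
Reactants: 14 tert-butyl ester of 13; 10 {[(3S,5E)-7-bromo-5-methylhepta-1,5-dien-3-yl]oxy}(tert-butyl)dimethylsilane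
Product: 15 tert-butyl (3R,5E,8S)-3-{[(4R)-4-benzyl-2-oxo-1,3-oxazolidin-3-yl]carbonyl}-8-{[tert-butyl(dimethyl)silyl]oxy}-6-methyl-2-methylidenedeca-5,9-dienoate
Conditions: NaN(SiMe3)2, THF, −78 °C; then 10, −78 to −40 °C
Reagents that add atoms: none
Why: Evans asymmetric alkylation: the chelated Z sodium enolate (an extended enolate that reacts at its α-carbon C7, as itaconate enolates do) is attacked by the allylic bromide on the face opposite the benzyl group of the (R)-auxiliary, which sets C7.

Step 10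
Reactants: 15 tert-butyl (3R,5E,8S)-3-{[(4R)-4-benzyl-2-oxo-1,3-oxazolidin-3-yl]carbonyl}-8-{[tert-butyl(dimethyl)silyl]oxy}-6-methyl-2-methylidenedeca-5,9-dienoate
Product: 16 tert-butyl (3R,5E,8S)-8-{[tert-butyl(dimethyl)silyl]oxy}-3-(hydroxymethyl)-6-methyl-2-methylidenedeca-5,9-dienoate
Conditions: LiBH4, MeOH (1 equiv), Et2O, 0 °C
Reagents that add atoms: none
Why: Reductive removal of the auxiliary: LiBH4 reduces the imide to the primary alcohol (C8) faster than it attacks the hindered tert-butyl acrylate.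

Step 11
Reactants: 16 tert-butyl (3R,5E,8S)-8-{[tert-butyl(dimethyl)silyl]oxy}-3-(hydroxymethyl)-6-methyl-2-methylidenedeca-5,9-dienoate
Product: 17 tert-butyl (3R,5E,8S)-8-{[tert-butyl(dimethyl)silyl]oxy}-3-formyl-6-methyl-2-methylidenedeca-5,9-dienoate
Conditions: Dess–Martin periodinane, NaHCO3, CH2Cl2, 0 °C; used at once
Reagents that add atoms: none
Why: Buffered Dess–Martin oxidation should give the α-branched aldehyde without epimerisation at C7 or migration of the exocyclic olefin.

Step 12
Reactants: 18 2-methylprop-2-en-1-ol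
Product: 19 3-(methoxymethoxy)-2-methylprop-1-ene
Conditions: MOMCl, iPr2NEt, CH2Cl2, 0 °C to rt
Reagents that add atoms: chloromethyl methyl ether (COCCl)
Why: Standard O-alkylation to the methoxymethyl ether.

Step 13
Reactants: 17 tert-butyl (3R,5E,8S)-8-{[tert-butyl(dimethyl)silyl]oxy}-3-formyl-6-methyl-2-methylidenedeca-5,9-dienoate; 19 3-(methoxymethoxy)-2-methylprop-1-ene
Product: 21 tert-butyl (3R,5E,8S)-8-{[tert-butyl(dimethyl)silyl]oxy}-3-[(1R,2R)-1-hydroxy-2-(methoxymethoxy)-3-methylbut-3-en-1-yl]-6-methyl-2-methylidenedeca-5,9-dienoate, via allylborane 20 (not isolated)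
Conditions: 19, sBuLi, THF, −78 °C; (−)-Ipc2BOMe; BF3·OEt2; then 17, −78 °C; ethanolamine work-up
Reagents that add atoms: none
Why: Asymmetric γ-alkoxyallylboration (Brown alkoxyallylboration): metalation of 19 next to oxygen and transfer to boron give the Z allylborane 20, whose chair transition state delivers the syn C8/C9 diol pattern, while the isopinocampheyl groups direct attack to the Si face of the aldehyde and so set C8 and C9 under reagent control.

Step 14
Reactants: 21 tert-butyl (3R,5E,8S)-8-{[tert-butyl(dimethyl)silyl]oxy}-3-[(1R,2R)-1-hydroxy-2-(methoxymethoxy)-3-methylbut-3-en-1-yl]-6-methyl-2-methylidenedeca-5,9-dienoate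
Product: 22 C8 angelate of 21
Conditions: angelic acid, 2,4,6-Cl3C6H2COCl, Et3N, PhMe, rt; then 21, 75 °C
Reagents that add atoms: angelic acid, (Z)-2-methylbut-2-enoic acid (C/C=C(/C)C(=O)O)
Why: Yamaguchi-type esterification through the mixed trichlorobenzoic anhydride, run without a nucleophilic catalyst, should acylate the hindered C8 hydroxyl while keeping the Z geometry of the angelate.

Step 15
Reactants: 22 C8 angelate of 21
Product: 23 C9 alcohol (22 without the methoxymethyl group)
Conditions: ZnBr2, nPrSH, CH2Cl2, 0 °C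
Reagents that add atoms: none
Why: Lewis acid/thiol acetal cleavage: ZnBr2 activates the acetal and the thiol captures the methoxymethyl cation, so the ether is cleaved at the acetal carbon within minutes while the silyl ether, the esters and the C9–O bond stay intact.

Step 16
Reactants: 23 C9 alcohol
Product: 24 C9 acetate (open-chain tert-butyl ester)
Conditions: Ac2O, pyridine, DMAP (cat.), CH2Cl2, 0 °C
Reagents that add atoms: acetic anhydride (CC(=O)OC(C)=O)
Why: Standard acetylation of the allylic C9 hydroxyl.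

Step 17
Reactants: 24 C9 acetate (open-chain tert-butyl ester)
Product: 25 open-chain acid (C12 carboxylic acid)
Conditions: TMSOTf, 2,6-lutidine, CH2Cl2, 0 °C; aq. work-up
Reagents that add atoms: none
Why: Silyl triflate-mediated cleavage of the tert-butyl ester (loss of isobutene from the O-silylated ester) under buffered conditions should spare the silyl ether and the allylic esters, and it is done before the acid-sensitive cyclodecadiene exists.

Step 18
Reactants: 25 open-chain acid
Product: 26 (1(10)Z,2S,4E,7R,8R,9R)-9-acetoxy-8-angeloyloxy-2-[(tert-butyldimethylsilyl)oxy]germacra-1(10),4,11(13)-trien-12-oic acid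
Conditions: second-generation Hoveyda–Grubbs catalyst (10 mol %), PhMe, 80 °C, 1 mM
Reagents that add atoms: none
Why: Ring-closing metathesis between the monosubstituted C1 olefin and the 1,1-disubstituted C10 olefin; the trisubstituted 4,5-olefin and the electron-poor acrylate should not take part, and the ten-membered ring should prefer the less strained Z olefin at C1=C10.

Step 19
Reactants: 26 (1(10)Z,2S,4E,7R,8R,9R)-9-acetoxy-8-angeloyloxy-2-[(tert-butyldimethylsilyl)oxy]germacra-1(10),4,11(13)-trien-12-oic acid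
Product: 27 (1(10)Z,2S,4E,6R,7S,8R,9R)-9-acetoxy-8-angeloyloxy-2-[(tert-butyldimethylsilyl)oxy]germacra-1(10),4,11(13)-trien-12,6-olide
Conditions: undivided cell, graphite anode, Pt cathode, constant current (2.2 F/mol), nBu4NBF4, 2,4,6-collidine, MeCN/HFIP (4:1), 0 °C, 5 mM
Reagents that add atoms: none
Why: Proposed new method: anodic oxidation of the carboxylate of 26 should give the 2-alkylacryloyloxy radical, which is bound to an sp2 carbon and therefore loses CO2 only slowly, so that it abstracts the allylic hydrogen from C6 through a six-membered 1,5-transfer (O–C12–C11–C7–C6–H); the C4–C5–C6 allyl radical is then oxidised at the anode to the allyl cation, which the carboxyl group captures at C6 while H2 forms at the cathode. The closest known reaction type is the anodic dehydrogenative lactonization of 2-alkylbenzoic acids to phthalides (aroyloxy radical, 1,5-hydrogen transfer, radical-polar crossover), moved here from a benzylic to an allylic C–H bond. Ring B closes in the 5-exo mode at the C6 terminus of the allyl cation, since attack at C4 would need a seven-membered ring. The new C6 stereocenter is controlled by ring A: the oxygen should reach only the face of C6 that puts H6 trans to H7, because a cis-fused lactone across C6–C7 of a (4E)-cyclodecene is strongly strained, and the 4E geometry is kept because the allyl cation cannot rotate inside the ring. The step needs site selectivity for C6–H over the equally placed C8–H, which the stronger and electron-poor C–H bond next to the angelate oxygen should secure, and it needs the carboxylate to be oxidised before the olefins, which holds because a carboxylate is oxidised at a lower potential than a trisubstituted olefin. The C1=C10 olefin carries two allylic oxygen substituents and should therefore be too electron-poor to attack the allyl cation across the ring.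

Step 20
Reactants: 27 (1(10)Z,2S,4E,6R,7S,8R,9R)-9-acetoxy-8-angeloyloxy-2-[(tert-butyldimethylsilyl)oxy]germacra-1(10),4,11(13)-trien-12,6-olide
Product: 28 (1(10)Z,2S,4E,6R,7S,8R,9R)-9-acetoxy-8-angeloyloxy-2-hydroxygermacra-1(10),4,11(13)-trien-12,6-olide (CNP0316477.1)
Conditions: HF·pyridine, pyridine, THF, 0 °C to rt
Reagents that add atoms: none
Why: Buffered fluoride desilylation should free the C2 hydroxyl without touching the esters or the α-methylene lactone.

## Compound list

1 | (S)-epichlorohydrin, (2S)-2-(chloromethyl)oxirane | ClC[C@@H]1CO1 | starting material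
2 | ethynyltrimethylsilane | C#C[Si](C)(C)C | starting material
3 | (2S)-1-chloro-5-(trimethylsilyl)pent-4-yn-2-ol | ClC[C@@H](O)CC#C[Si](C)(C)C | intermediate
4 | (2S)-2-[3-(trimethylsilyl)prop-2-yn-1-yl]oxirane | C1[C@@H](O1)CC#C[Si](C)(C)C | intermediate
5 | (3S)-6-(trimethylsilyl)hex-1-en-5-yn-3-ol | C=C[C@@H](O)CC#C[Si](C)(C)C | intermediate
6 | tert-butyldimethyl{[(3S)-6-(trimethylsilyl)hex-1-en-5-yn-3-yl]oxy}silane | C=C[C@@H](O[Si](C)(C)C(C)(C)C)CC#C[Si](C)(C)C | intermediate
7 | tert-butyl{[(3S)-hex-1-en-5-yn-3-yl]oxy}dimethylsilane | C=C[C@@H](O[Si](C)(C)C(C)(C)C)CC#C | intermediate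
8 | [(1E,4S)-4-{[tert-butyl(dimethyl)silyl]oxy}-2-methylhexa-1,5-dien-1-yl]dimethylalane | C=C[C@@H](O[Si](C)(C)C(C)(C)C)C/C(C)=C/[Al](C)C | intermediate
9 | (2E,5S)-5-{[tert-butyl(dimethyl)silyl]oxy}-3-methylhepta-2,6-dien-1-ol | C=C[C@@H](O[Si](C)(C)C(C)(C)C)C/C(C)=C/CO | intermediate
10 | {[(3S,5E)-7-bromo-5-methylhepta-1,5-dien-3-yl]oxy}(tert-butyl)dimethylsilane | C=C[C@@H](O[Si](C)(C)C(C)(C)C)C/C(C)=C/CBr | intermediate
11 | itaconic anhydride, 3-methylideneoxolane-2,5-dione | C=C1CC(=O)OC1=O | starting material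
12 | (4R)-4-benzyl-1,3-oxazolidin-2-one | O=C1N[C@H](Cc2ccccc2)CO1 | starting material
13 | 4-[(4R)-4-benzyl-2-oxo-1,3-oxazolidin-3-yl]-2-methylidene-4-oxobutanoic acid | C=C(CC(=O)N1[C@H](Cc2ccccc2)COC1=O)C(=O)O | intermediate
14 | tert-butyl 4-[(4R)-4-benzyl-2-oxo-1,3-oxazolidin-3-yl]-2-methylidene-4-oxobutanoate | C=C(CC(=O)N1[C@H](Cc2ccccc2)COC1=O)C(=O)OC(C)(C)C | intermediate
15 | tert-butyl (3R,5E,8S)-3-{[(4R)-4-benzyl-2-oxo-1,3-oxazolidin-3-yl]carbonyl}-8-{[tert-butyl(dimethyl)silyl]oxy}-6-methyl-2-methylidenedeca-5,9-dienoate | C=C[C@@H](O[Si](C)(C)C(C)(C)C)C/C(C)=C/C[C@H](C(=C)C(=O)OC(C)(C)C)C(=O)N1[C@H](Cc2ccccc2)COC1=O | intermediate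
16 | tert-butyl (3R,5E,8S)-8-{[tert-butyl(dimethyl)silyl]oxy}-3-(hydroxymethyl)-6-methyl-2-methylidenedeca-5,9-dienoate | C=C[C@@H](O[Si](C)(C)C(C)(C)C)C/C(C)=C/C[C@H](C(=C)C(=O)OC(C)(C)C)CO | intermediate
17 | tert-butyl (3R,5E,8S)-8-{[tert-butyl(dimethyl)silyl]oxy}-3-formyl-6-methyl-2-methylidenedeca-5,9-dienoate | C=C[C@@H](O[Si](C)(C)C(C)(C)C)C/C(C)=C/C[C@H](C(=C)C(=O)OC(C)(C)C)C=O | intermediate
18 | 2-methylprop-2-en-1-ol | C=C(C)CO | starting material
19 | 3-(methoxymethoxy)-2-methylprop-1-ene | C=C(C)COCOC | intermediate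
20 | (Z)-[3-(methoxymethoxy)-2-methylprop-2-en-1-yl]diisopinocampheylborane (isopinocampheyl groups from (+)-α-pinene) | COCO/C=C(/C)CB([C@@H]1C[C@@H]2C[C@H]([C@H]1C)C2(C)C)[C@@H]1C[C@@H]2C[C@H]([C@H]1C)C2(C)C | intermediate
21 | tert-butyl (3R,5E,8S)-8-{[tert-butyl(dimethyl)silyl]oxy}-3-[(1R,2R)-1-hydroxy-2-(methoxymethoxy)-3-methylbut-3-en-1-yl]-6-methyl-2-methylidenedeca-5,9-dienoate | C=C[C@@H](O[Si](C)(C)C(C)(C)C)C/C(C)=C/C[C@H](C(=C)C(=O)OC(C)(C)C)[C@@H](O)[C@H](OCOC)C(C)=C | intermediate
22 | tert-butyl (3R,5E,8S)-8-{[tert-butyl(dimethyl)silyl]oxy}-3-[(1R,2R)-2-(methoxymethoxy)-3-methyl-1-{[(2Z)-2-methylbut-2-enoyl]oxy}but-3-en-1-yl]-6-methyl-2-methylidenedeca-5,9-dienoate | C=C[C@@H](O[Si](C)(C)C(C)(C)C)C/C(C)=C/C[C@H](C(=C)C(=O)OC(C)(C)C)[C@@H](OC(=O)/C(C)=C\C)[C@H](OCOC)C(C)=C | intermediate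
23 | tert-butyl (3R,5E,8S)-8-{[tert-butyl(dimethyl)silyl]oxy}-3-[(1R,2R)-2-hydroxy-3-methyl-1-{[(2Z)-2-methylbut-2-enoyl]oxy}but-3-en-1-yl]-6-methyl-2-methylidenedeca-5,9-dienoate | C=C[C@@H](O[Si](C)(C)C(C)(C)C)C/C(C)=C/C[C@H](C(=C)C(=O)OC(C)(C)C)[C@@H](OC(=O)/C(C)=C\C)[C@H](O)C(C)=C | intermediate
24 | tert-butyl (3R,5E,8S)-3-[(1R,2R)-2-acetoxy-3-methyl-1-{[(2Z)-2-methylbut-2-enoyl]oxy}but-3-en-1-yl]-8-{[tert-butyl(dimethyl)silyl]oxy}-6-methyl-2-methylidenedeca-5,9-dienoate | C=C[C@@H](O[Si](C)(C)C(C)(C)C)C/C(C)=C/C[C@H](C(=C)C(=O)OC(C)(C)C)[C@@H](OC(=O)/C(C)=C\C)[C@H](OC(C)=O)C(C)=C | intermediate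
25 | (3R,5E,8S)-3-[(1R,2R)-2-acetoxy-3-methyl-1-{[(2Z)-2-methylbut-2-enoyl]oxy}but-3-en-1-yl]-8-{[tert-butyl(dimethyl)silyl]oxy}-6-methyl-2-methylidenedeca-5,9-dienoic acid | C=C[C@@H](O[Si](C)(C)C(C)(C)C)C/C(C)=C/C[C@H](C(=C)C(=O)O)[C@@H](OC(=O)/C(C)=C\C)[C@H](OC(C)=O)C(C)=C | intermediate
26 | (1(10)Z,2S,4E,7R,8R,9R)-9-acetoxy-8-angeloyloxy-2-[(tert-butyldimethylsilyl)oxy]germacra-1(10),4,11(13)-trien-12-oic acid | C=C(C(=O)O)[C@H]1C/C=C(\C)C[C@H](O[Si](C)(C)C(C)(C)C)/C=C(/C)[C@@H](OC(C)=O)[C@@H]1OC(=O)/C(C)=C\C | intermediate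
27 | (1(10)Z,2S,4E,6R,7S,8R,9R)-9-acetoxy-8-angeloyloxy-2-[(tert-butyldimethylsilyl)oxy]germacra-1(10),4,11(13)-trien-12,6-olide | C=C1C(=O)O[C@@H]2/C=C(\C)C[C@H](O[Si](C)(C)C(C)(C)C)/C=C(/C)[C@@H](OC(C)=O)[C@H](OC(=O)/C(C)=C\C)[C@@H]12 | intermediate
28 | (1(10)Z,2S,4E,6R,7S,8R,9R)-9-acetoxy-8-angeloyloxy-2-hydroxygermacra-1(10),4,11(13)-trien-12,6-olide (CNP0316477.1) | C=C1C(=O)O[C@@H]2/C=C(\C)C[C@H](O)/C=C(/C)[C@@H](OC(C)=O)[C@H](OC(=O)/C(C)=C\C)[C@@H]12 | target

## Step count and risks

Total step count: 20. Longest linear sequence: 17 steps (steps 1–6, 9–11, 13–20).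

Steps most likely to fail:

Step 19 (proposed new method). The carboxyl radical may add to C5 of the 4,5-olefin instead of abstracting H6, the allyl cation may be captured across the ring by the C1=C10 olefin, or the olefins may be oxidised at the anode before the carboxylate. The fallback brings in the C6 oxygen by known allylic oxidation and closes the same O–C6 bond by an SN2 reaction. It sets out from 24: ring-closing metathesis (second-generation Hoveyda–Grubbs catalyst, PhMe, 80 °C) would give the macrocyclic tert-butyl ester F1. CrO3/3,5-dimethylpyrazole (CH2Cl2, −20 °C) should oxidise the C6 methylene, the allylic CH2 on the CH terminus of the 4,5-olefin, to the 6-ketone F2. Corey–Bakshi–Shibata reduction ((S)-2-methyl-CBS-oxazaborolidine, catecholborane, −78 °C) would give the 6S alcohol F3. TMSOTf/2,6-lutidine would then free the hydroxy acid F4, in which the 6S hydroxyl should not lactonise on its own because that would need the strained cis-fused lactone. Mitsunobu lactonization (PPh3, DIAD, PhMe, high dilution) would form the O–C6 bond with inversion at C6 and come back to the route at 27.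

Step 18. Cross-metathesis oligomerisation may outrun ring closure because the open-chain acid has no conformational bias toward the strained ten-membered ring, and part of the material may close to the E olefin at C1=C10. The fallback closes the lactone before the carbocycle. It sets out from 25: the anodic lactonization of step 19 (same cell and electrolyte) would be run on the open-chain acid to give the α-methylene lactone F5, whose trans-fused butyrolactone holds the vinyl-bearing and isopropenyl-bearing arms on neighbouring ring carbons. Ring-closing metathesis of this pre-organised diene (second-generation Hoveyda–Grubbs catalyst, PhMe, 80 °C, 1 mM) would come back to the route at 27.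

Step 14. Acyl transfer to the hindered C8 hydroxyl may be slow enough for the Z enoate to isomerise to the E enoate (tiglate). The fallback builds the Z olefin on the alcohol instead of transferring it. It sets out from 21: esterification with 2-[bis(2,2,2-trifluoroethoxy)phosphoryl]propanoic acid (DCC, DMAP, CH2Cl2) would give the phosphonopropionate F6 (epimers at the phosphonate carbon). Still–Gennari olefination with acetaldehyde (KN(SiMe3)2, 18-crown-6, THF, −78 °C) should then give the Z trisubstituted enoate and come back to the route at 22.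

## Further compounds

F1 | step 19 | tert-butyl (1(10)Z,2S,4E,7R,8R,9R)-9-acetoxy-8-angeloyloxy-2-[(tert-butyldimethylsilyl)oxy]germacra-1(10),4,11(13)-trien-12-oate | C=C(C(=O)OC(C)(C)C)[C@H]1C/C=C(\C)C[C@H](O[Si](C)(C)C(C)(C)C)/C=C(/C)[C@@H](OC(C)=O)[C@@H]1OC(=O)/C(C)=C\C
F2 | step 19 | tert-butyl (1(10)Z,2S,4E,7R,8R,9R)-9-acetoxy-8-angeloyloxy-2-[(tert-butyldimethylsilyl)oxy]-6-oxogermacra-1(10),4,11(13)-trien-12-oate | C=C(C(=O)OC(C)(C)C)[C@H]1C(=O)/C=C(\C)C[C@H](O[Si](C)(C)C(C)(C)C)/C=C(/C)[C@@H](OC(C)=O)[C@@H]1OC(=O)/C(C)=C\C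
F3 | step 19 | tert-butyl (1(10)Z,2S,4E,6S,7S,8R,9R)-9-acetoxy-8-angeloyloxy-2-[(tert-butyldimethylsilyl)oxy]-6-hydroxygermacra-1(10),4,11(13)-trien-12-oate | C=C(C(=O)OC(C)(C)C)[C@H]1[C@@H](O)/C=C(\C)C[C@H](O[Si](C)(C)C(C)(C)C)/C=C(/C)[C@@H](OC(C)=O)[C@@H]1OC(=O)/C(C)=C\C
F4 | step 19 | (1(10)Z,2S,4E,6S,7S,8R,9R)-9-acetoxy-8-angeloyloxy-2-[(tert-butyldimethylsilyl)oxy]-6-hydroxygermacra-1(10),4,11(13)-trien-12-oic acid | C=C(C(=O)O)[C@H]1[C@@H](O)/C=C(\C)C[C@H](O[Si](C)(C)C(C)(C)C)/C=C(/C)[C@@H](OC(C)=O)[C@@H]1OC(=O)/C(C)=C\C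
F5 | step 18 | α-methylene-γ-butyrolactone corresponding to 27 with the C1=C10 bond replaced by a vinyl group on C2 and an isopropenyl group on C9 (2S,4E,6R,7S,8R,9R) | C=C1C(=O)O[C@H](/C=C(\C)C[C@H](O[Si](C)(C)C(C)(C)C)C=C)[C@H]1[C@@H](OC(=O)/C(C)=C\C)[C@H](OC(C)=O)C(C)=C
F6 | step 14 | C8 2-[bis(2,2,2-trifluoroethoxy)phosphoryl]propanoate of 21 (epimers at the phosphonate carbon) | C=C[C@@H](O[Si](C)(C)C(C)(C)C)C/C(C)=C/C[C@H](C(=C)C(=O)OC(C)(C)C)[C@@H](OC(=O)C(C)P(=O)(OCC(F)(F)F)OCC(F)(F)F)[C@H](OCOC)C(C)=C
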